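Readings and results come from a simulation with made-up constants, noise included.

G, the gas held at constant pressure, is the reagent to balance first. Its solution saturates at 26 mM, less than larch's D at 0.15 M. Take one G per J as a working assumption, and write dissolved G as gas in against J out.

| flask | D | G | Z | Q | remark | time |
|---|---|---|---|---|---|---|
| Wednesday's | 0.16 M | 26 mM (held) | 4.8 mol% | 0.14 mol% | run made earlier |  |
| Sunday's | 0.64 M | 26 mM (held) | 4.8 mol% | 0.14 mol% | run made earlier |  |
| Tuesday's | 1.8 M | 26 mM (held) | 4.8 mol% | 0.14 mol% | run made earlier |  |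
| larch | 0.15 M | 26 mM (held) | 4.8 mol% | 0.14 mol% |  | 50 h |
| cedar | 0.30 M | 26 mM (held) | 4.8 mol% | 0.14 mol% |  | 50 h |
| alder | 0.60 M | 26 mM (held) | 4.8 mol% | 0.14 mol% |  | 50 h |
| oak | 1.2 M | 26 mM (held) | 4.8 mol% | 0.14 mol% |  | 50 h |
| maple | 2.5 M | 26 mM (held) | 4.8 mol% | 0.14 mol% |  | 50 h |

- Wednesday's (time / h: J / %, D / %): 4.00: 2, 63; 12.0: 3, 30; 25.0: 8, 11; 40.0: 19, 8; 48.0: 24, 0
- Sunday's (time / h: J / %, D / %): 10.0: 11, 0; 20.0: 27, 0; 30.0: 33, 4; 40.0: 44, 1; 48.0: 53, 2
- Tuesday's (time / h: J / %, D / %): 4.00: 5, 2; 12.0: 7, 1; 25.0: 22, 0; 40.0: 34, 0; 48.0: 42, 0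

(scatter of a reading: 2 percentage points)

1. [J] at the end for larch, cedar, alder, oak, maple, in this order
2. how that number moves from the first to the last of them (falls, then rises / rises all the way / falls all the way / rises, then falls / hardly changes)

- the numbers in the tables scatter with a standard deviation of 2 percentage points
- at the start none of G is in solution
- "hardly changes" means that all values lie within two and a half points (for a concentration: within two and a half percent of the largest)

Read rates, as my own reckoning. Sunday's run makes 53 % of its charge in 48.0 h. Take that pace per charge as a working assumption for the larger charges. Equal loadings do not give it: Wednesday's run, with Z at 4.8 mol% and Q at 0.14 mol% as on Sunday, makes 24 % in 48.0 h, less than Sunday's run. On Tuesday's charge the assumed pace asks for 0.0199 M h⁻¹. Tuesday's run makes 42 % in 48.0 h, so it delivers 0.0158 M h⁻¹. Call this reading the gas ceiling, the molar rate of J that the gas feeds once the charge asks for more. It carries the scatter of 2 percentage points. At that rate the saturated content lasts 1.65 h, so gas in must keep pace with J out. Treat gas uptake as the rate-limiting step, since the ceiling is lower than the pace asked for.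

Now take maple. Sunday's pace asks for 0.0276 M h⁻¹, faster than the ceiling, so the slowing factor is 0.572. Held over 50 h, that gives 0.787 M of J in maple instead of 1.38 M. Oak at Sunday's pace reaches 0.662 M, less than maple's figure, so my row still rises.

The forecast gives 0.037 M, 0.12 M, 0.32 M, 0.6 M and 1.02 M, and its shape is rises all the way. It reads Tuesday's yield as a sign that “gas supply is starting to limit the rate”. Its maple value is higher than mine.

The flask gives 0.0326 M, 0.118 M, 0.324 M, 0.628 M and 0.828 M, and the shape is rises all the way.

    D + Z → Z + E (k = 13.0 M⁻¹ h⁻¹)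
    L + Q + E → Q + J (k = 1200 M⁻² h⁻¹)
    G ⇌ L, rate k3*(csat - [L]) (kL = 0.690 h⁻¹)

At 50.0 h, maple holds L at 0.00232 M, against saturation at 26 mM. Multiply the gas ceiling by the time again to get 0.787 M. Maple's J stands at 1.05 of that figure. Oak's J, at 0.628 M, stands at 0.798 of it, with L at 0.00967 M.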